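**Assumption:** the target has no stereocentre and no stereogenic double bond (each alkene ends in a gem-dimethyl group), so it is achiral and the route makes this one compound.

**Retrosynthetic overview**
- Each prenyl group is cut between its CH2 and its CH=CMe2 part: clusiaphenone B goes back to a 3,5-bis(dimethylaminomethyl) Mannich base plus two isobutenylboron units (the proposed new step, via o-quinone methides).
- The two ring–CH2 bonds go back to 2,4,6-trihydroxybenzophenone by a double phenol Mannich reaction.
- The aryl–C(O) bond goes back to phloroglucinol and benzonitrile (Houben–Hoesch).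
- No ring is built: both benzene rings are bought. Bond order is aryl ketone, then two ring–CH2 bonds, then two CH2–CH= bonds.

**Step 1**
Reactants: 1 phloroglucinol (benzene-1,3,5-triol, anhydrous); 2 benzonitrile
Product: 4 phenyl(2,4,6-trihydroxyphenyl)methanone, via ketiminium chloride 3 (not isolated)
Conditions: HCl (g), ZnCl2 (0.2 equiv), Et2O, 0 °C, 48 h; then H2O, reflux, 2 h
Reagents that add atoms: hydrogen chloride, Cl (ends in intermediate 3 and in the ammonium salt, not in 4); water, O (the ketone oxygen of 4)
Why: Houben–Hoesch acylation, in which HCl/ZnCl2 turns the nitrile into a nitrilium-type electrophile that attacks one of the three equivalent ring carbons of phloroglucinol, the precipitated ketiminium salt 3 deactivates the ring against a second acylation, and boiling water hydrolyses it to the ketone; no stereocentre is formed.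

**Step 2**
Reactants: 4 phenyl(2,4,6-trihydroxyphenyl)methanone; 5 bis(dimethylamino)methane
Product: 7 {3,5-bis[(dimethylamino)methyl]-2,4,6-trihydroxyphenyl}(phenyl)methanone, via mono-Mannich base 6 (not isolated)
Conditions: 5 (2.3 equiv), 1,4-dioxane, 23 °C then 50 °C, 6 h; product filtered off
Reagents that add atoms: none
Why: Phenol Mannich reaction (aminomethylation), in which the acidic acylphloroglucinol protonates the aminal to release N,N-dimethylmethyleneiminium, which is captured by the only two free ring carbons (C3 and C5), so exactly two CH2NMe2 groups are installed; no stereocentre is formed.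

**Step 3**
Reactants: 7 {3,5-bis[(dimethylamino)methyl]-2,4,6-trihydroxyphenyl}(phenyl)methanone; 8 (2-methylprop-1-en-1-yl)boronic acid
Product: 12 clusiaphenone B, via first o-quinone methide 9 (not isolated), via monoprenyl Mannich base 10 (not isolated), via second o-quinone methide 11 (not isolated)
Conditions: 8 (3.0 equiv), 1,4-dioxane (0.05 M), 85 °C, slow N2 sweep, 12 h; then 5% aq. AcOH
Reagents that add atoms: none
Why: Proposed new method: a deaminative, boron-templated conjugate alkenylation that builds each prenyl group from the Mannich CH2 carbon and the isobutenyl unit of 8. The acidic, zwitterionic Mannich base expels dimethylamine in an E1cB-type step (helped by N→B coordination) to give o-quinone methide 9 (later 11); 8 binds the o-quinone methide carbonyl oxygen as a four-coordinate boronate and passes its alkenyl group to the exocyclic CH2 through a six-membered transition state, which re-aromatises the ring and gives ArCH2–CH=CMe2 with the double bond fixed in place. Because every ring carbon of 7 is already substituted, O-prenylation, a third dearomatising C-prenylation and methylene-bridged dimers are blocked, and exactly two prenyl groups can form; no stereocentre is created. The closest known reaction types are the Petasis borono-Mannich reaction and the conjugate addition of alkenylboronates to o-quinone methides.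

**Compound list**
1 | phloroglucinol (benzene-1,3,5-triol) | Oc1cc(O)cc(O)c1 | starting material
2 | benzonitrile | N#Cc1ccccc1 | starting material
3 | phenyl(2,4,6-trihydroxyphenyl)methaniminium chloride (ketiminium chloride) | [NH2+]=C(c1ccccc1)c1c(O)cc(O)cc1O.[Cl-] | intermediate
4 | phenyl(2,4,6-trihydroxyphenyl)methanone (2,4,6-trihydroxybenzophenone) | O=C(c1ccccc1)c1c(O)cc(O)cc1O | intermediate
5 | bis(dimethylamino)methane (N,N,N',N'-tetramethylmethanediamine) | CN(C)CN(C)C | starting material
6 | {3-[(dimethylamino)methyl]-2,4,6-trihydroxyphenyl}(phenyl)methanone (mono-Mannich base) | CN(C)Cc1c(O)cc(O)c(C(=O)c2ccccc2)c1O | intermediate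
7 | {3,5-bis[(dimethylamino)methyl]-2,4,6-trihydroxyphenyl}(phenyl)methanone (bis-Mannich base) | CN(C)Cc1c(O)c(CN(C)C)c(O)c(C(=O)c2ccccc2)c1O | intermediate
8 | (2-methylprop-1-en-1-yl)boronic acid | CC(C)=CB(O)O | starting material
9 | 4-benzoyl-2-[(dimethylamino)methyl]-3,5-dihydroxy-6-methylidenecyclohexa-2,4-dien-1-one (first o-quinone methide) | C=C1C(=O)C(CN(C)C)=C(O)C(C(=O)c2ccccc2)=C1O | intermediate
10 | {3-[(dimethylamino)methyl]-2,4,6-trihydroxy-5-(3-methylbut-2-en-1-yl)phenyl}(phenyl)methanone (monoprenyl Mannich base) | CC(C)=CCc1c(O)c(CN(C)C)c(O)c(C(=O)c2ccccc2)c1O | intermediate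
11 | 4-benzoyl-3,5-dihydroxy-6-methylidene-2-(3-methylbut-2-en-1-yl)cyclohexa-2,4-dien-1-one (second o-quinone methide) | C=C1C(=O)C(CC=C(C)C)=C(O)C(C(=O)c2ccccc2)=C1O | intermediate
12 | clusiaphenone B ([2,4,6-trihydroxy-3,5-bis(3-methylbut-2-en-1-yl)phenyl](phenyl)methanone) | CC(C)=CCc1c(O)c(CC=C(C)C)c(O)c(C(=O)c2ccccc2)c1O | target

**Total step count:** 3
**Longest linear sequence:** 3 steps (1 → 4 → 7 → 12)

**Three steps most likely to fail**

Step 3 (the proposed new step) is the most likely to fail. Amine loss may be sluggish at 85 °C, or the o-quinone methides 9 and 11 may be diverted into hetero-Diels–Alder adducts or oligomers before the alkenyl group is transferred. The fallback uses known chemistry, sets out from 4 and comes back to the route at 12. Compound 4 is C-prenylated as its phenoxide in water with 1-bromo-3-methylbut-2-ene (1.1 equiv) in 10% aq. KOH at 0 °C, giving 3-prenyl-2,4,6-trihydroxybenzophenone F1. F1 is isolated and put through the same aqueous KOH prenylation a second time to give 12. Yields are expected to be modest because O-prenylation and over-prenylation compete, but the product is separable by chromatography.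

Step 2 is the next most likely to fail. The second aminomethylation may stall at 6, or the zwitterionic product 7 may be hard to isolate cleanly. The fallback sets out from 4 and comes back at 7. A double Vilsmeier–Haack formylation of 4 (POCl3, DMF, MeCN, 0 to 23 °C; then H2O, 60 °C) gives 3,5-diformyl-2,4,6-trihydroxybenzophenone F2. A double reductive amination of F2 (Me2NH·HCl, Et3N, NaBH(OAc)3, 1,2-dichloroethane, 0 to 23 °C) then gives 7.

Step 1 is the third. Benzonitrile is a slow Hoesch partner, the phloroglucinol must be strictly anhydrous, and the diaryl ketiminium salt may hydrolyse incompletely. The fallback sets out from 1 and comes back at 4. Compound 1 is O-methylated (Me2SO4, K2CO3, acetone, reflux) to 1,3,5-trimethoxybenzene F3. Friedel–Crafts benzoylation of F3 (benzoyl chloride, AlCl3, CH2Cl2, 0 °C) gives 2,4,6-trimethoxybenzophenone F4. Exhaustive demethylation of F4 (BBr3, CH2Cl2, −78 to 23 °C; then H2O) gives 4.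

**Further compounds**
F1 | step 3 | 3-prenyl-2,4,6-trihydroxybenzophenone ([2,4,6-trihydroxy-3-(3-methylbut-2-en-1-yl)phenyl](phenyl)methanone) | CC(C)=CCc1c(O)cc(O)c(C(=O)c2ccccc2)c1O
F2 | step 2 | 3,5-diformyl-2,4,6-trihydroxybenzophenone (5-benzoyl-2,4,6-trihydroxybenzene-1,3-dicarbaldehyde) | O=Cc1c(O)c(C=O)c(O)c(C(=O)c2ccccc2)c1O
F3 | step 1 | 1,3,5-trimethoxybenzene | COc1cc(OC)cc(OC)c1
F4 | step 1 | 2,4,6-trimethoxybenzophenone (phenyl(2,4,6-trimethoxyphenyl)methanone) | COc1cc(OC)c(C(=O)c2ccccc2)c(OC)c1
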